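The C1–C10 oxirane bond is traced back to an E‑configured C1=C10 olefin in the ten‑membered ring. The route exploits that, across this olefin, the methyl carbon C14 and ring carbon C2 are cis. A temporary sulfur bridge C14–S–C2 is therefore installed first, inside an eleven‑membered thiacycle fused to the butenolide; this ring carries a vinyl group (C1) on C2 and a methylene group on C10. Transannular ring‑closing metathesis then forms C1=C10, closing a 2,5‑dihydrothiophene and the ten‑membered carbocycle in one operation, with trans geometry enforced in the carbocycle. Raney Ni excises sulfur (C14 becomes CH3), and peripheral double epoxidation finishes the target.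

Key step: step 12

Remark: germacrane numbering of the target is used for all intermediates (ring C1–C10, lactone carbons C11/C12, acetoxymethyl C13, C14 on C10, C15 on C4). Compounds 1, 6 and 8 are assumed to be commercial. The sulfur‑bearing C2 stereocentre is temporary and is erased in step 13. The CIP descriptor at C6 changes from R to S in the last step without any change of configuration.

Step 1
Reactants: 1 (2R)-2-vinyloxirane
Product: 2 (3S)-hex-1-en-5-yn-3-ol
Conditions: LiC≡CH·H2NCH2CH2NH2, DMSO, 0 °C to rt; then H2O
Reagents that add atoms: lithium acetylide–ethylenediamine complex, [Li+].[C-]#C.NCCN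
Why: SN2 epoxide opening by the acetylide at the unsubstituted CH2 terminus leaves the C–O stereocentre untouched, so the (R)-epoxide should give the (S)-alcohol (change of CIP priorities only).

Step 2
Reactants: 2 (3S)-hex-1-en-5-yn-3-ol
Product: 4 (3S,5E)-6-iodo-5-methylhexa-1,5-dien-3-ol, via alkenylalane 3 (not isolated)
Conditions: AlMe3 (3 equiv), Cp2ZrCl2 (0.25 equiv), CH2Cl2, 0 °C to rt; then I2, THF, −30 °C; aqueous work-up
Reagents that add atoms: trimethylaluminium, C[Al](C)C; iodine, II
Why: Negishi zirconium-catalysed carboalumination adds CH3 and Al syn across the terminal alkyne (Al at the terminus), and iodinolysis with retention gives the E-alkenyl iodide, the alkene and the aluminium alkoxide being spectators.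

Step 3
Reactants: 4 (3S,5E)-6-iodo-5-methylhexa-1,5-dien-3-ol
Product: 5 S-[(3R,5E)-6-iodo-5-methylhexa-1,5-dien-3-yl] ethanethioate
Conditions: PPh3, DIAD, AcSH, THF, 0 °C
Reagents that add atoms: thioacetic acid, CC(=O)S
Why: Mitsunobu reaction, in which thioacetate displaces the activated allylic alcohol with inversion to give the 3R thioester, the configuration that later lets sulfur sit in the plane of the C1=C10 olefin of the crown conformer.

Step 4
Reactants: 6 3-chloro-2-(chloromethyl)prop-1-ene
Product: 7 tributyl[2-(chloromethyl)prop-2-en-1-yl]stannane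
Conditions: Bu3SnH, LiN(iPr)2, THF, −78 °C; then 6 (3 equiv), −78 °C
Reagents that add atoms: tributyltin hydride, CCCC[SnH](CCCC)CCCC
Why: nucleophilic substitution of one allylic chloride by the stannyl anion (SN2 and SN2′ give the same product), with excess dichloride suppressing double substitution.

Step 5
Reactants: 8 furan-3,4-diyldimethanol
Product: 9 [4-(hydroxymethyl)furan-3-yl]methyl acetate
Conditions: Ac2O (1.0 equiv), pyridine, CH2Cl2, 0 °C
Reagents that add atoms: acetic anhydride, CC(=O)OC(C)=O
Why: statistical mono-acylation of a symmetric diol, from which diol and diacetate are separable and recyclable.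

Step 6
Reactants: 9 [4-(hydroxymethyl)furan-3-yl]methyl acetate
Product: 10 (4-formylfuran-3-yl)methyl acetate
Conditions: MnO2 (activated), CH2Cl2, rt
Reagents that add atoms: none
Why: MnO2 oxidation of a furylic (benzylic-type) primary alcohol should stop at the aldehyde and leave the acetate alone.

Step 7
Reactants: 10 (4-formylfuran-3-yl)methyl acetate; 7 tributyl[2-(chloromethyl)prop-2-en-1-yl]stannane
Product: 11 {4-[(1S)-3-(chloromethyl)-1-hydroxybut-3-en-1-yl]furan-3-yl}methyl acetate
Conditions: (S)-BINOL (20 mol %), Ti(OiPr)4 (10 mol %), 4 Å MS, CH2Cl2, −20 °C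
Reagents that add atoms: none
Why: Keck catalytic asymmetric allylation, in which the (S)-BINOL–titanium Lewis acid should direct the allylstannane to the aldehyde face that gives the 1S carbinol (C8 of the target), while the allylic chloride of the bifunctional stannane is carried through.

Step 8
Reactants: 11 {4-[(1S)-3-(chloromethyl)-1-hydroxybut-3-en-1-yl]furan-3-yl}methyl acetate
Product: 12 (1S)-1-[4-(acetoxymethyl)furan-3-yl]-3-(chloromethyl)but-3-en-1-yl 2-methylpropanoate
Conditions: (iPrCO)2O, pyridine, DMAP (cat.), CH2Cl2, 0 °C
Reagents that add atoms: isobutyric anhydride, CC(C)C(=O)OC(=O)C(C)C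
Why: DMAP-catalysed acylation installs the C8 isobutyrate under conditions too weakly basic for the alcohol to cyclise onto the allylic chloride.

Step 9
Reactants: 12 (1S)-1-[4-(acetoxymethyl)furan-3-yl]-3-(chloromethyl)but-3-en-1-yl 2-methylpropanoate
Product: 13 (1S)-1-[4-(acetoxymethyl)-2-hydroxy-5-oxo-2,5-dihydrofuran-3-yl]-3-(chloromethyl)but-3-en-1-yl 2-methylpropanoate
Conditions: O2, hν (visible), tetraphenylporphyrin (cat.), iPr2NEt, CH2Cl2, −78 °C
Reagents that add atoms: oxygen, O=O
Why: singlet-oxygen [4+2] cycloaddition to the furan followed by Kornblum–DeLaMare-type fragmentation of the endoperoxide, in which the hindered amine should remove the less encumbered bridgehead H next to CH2OAc and so place the lactone carbonyl at C12 and the hemiacetal at C6.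

Step 10
Reactants: 13 (1S)-1-[4-(acetoxymethyl)-2-hydroxy-5-oxo-2,5-dihydrofuran-3-yl]-3-(chloromethyl)but-3-en-1-yl 2-methylpropanoate; 5 S-[(3R,5E)-6-iodo-5-methylhexa-1,5-dien-3-yl] ethanethioate
Product: 16 methyl (2Z,4S)-2-(acetoxymethyl)-3-formyl-6-({[(3R,5E)-6-iodo-5-methylhexa-1,5-dien-3-yl]sulfanyl}methyl)-4-(2-methylpropanoyloxy)hepta-2,6-dienoate, via thiol 14 (not isolated), via sulfide lactol 15 (not isolated)
Conditions: 5, pyrrolidine (1.0 equiv), degassed DMF, 0 °C; then 13, Cs2CO3 (2.2 equiv), 0 °C; then MeI, 0 °C to rt
Reagents that add atoms: iodomethane, CI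
Why: aminolysis frees the thiol, its thiolate displaces the primary allylic chloride (SN2) to join the two fragments, and O-methylation of the ring-opened caesium carboxylate of the pseudo-acid unveils the Z-configured C6 aldehyde, both stereocentres being untouched.

Step 11
Reactants: 16 methyl (2Z,4S)-2-(acetoxymethyl)-3-formyl-6-({[(3R,5E)-6-iodo-5-methylhexa-1,5-dien-3-yl]sulfanyl}methyl)-4-(2-methylpropanoyloxy)hepta-2,6-dienoate
Product: 18 eleven-membered thiacycle fused to the 13-acetoxy butenolide (2R,6R,8S,4E; C2 vinyl and C10 methylene), via hydroxy ester 17 (not isolated)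
Conditions: CrCl2 (6 equiv), NiCl2 (2 mol %), N-[2-(4-isopropyl-4,5-dihydrooxazol-2-yl)-6-methylphenyl]methanesulfonamide (the enantiomer that gives the 6R carbinol), Et3N, THF, 3 mM (slow addition), 25 °C; then aq. NH4Cl; PPTS (cat.), CH2Cl2
Reagents that add atoms: none
Why: intramolecular Nozaki–Hiyama–Kishi coupling of the E-alkenyl iodide (geometry retained) with the C6 aldehyde closes the eleven-membered ring and the E-γ-hydroxy ester lactonises to the butenolide; the C6 carbinol should be set by the chiral sulfonamide ligand on chromium (the ligand enantiomer being chosen by trial), and C6 epimers are separable.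

Step 12
Reactants: 18 eleven-membered thiacycle fused to the 13-acetoxy butenolide
Product: 19 (2R,6R,8S)-13-acetoxy-2,14-epithio-8-(isobutyryloxy)germacra-1(10),4E,7(11)-trien-6,12-olide
Conditions: second-generation Grubbs catalyst RuCl2(H2IMes)(PCy3)(=CHPh) (10 mol %), 1,4-benzoquinone (20 mol %), toluene, 2 mM, 60 °C
Reagents that add atoms: none
Why: Ring-closing olefin metathesis by the Chauvin [2+2]/retro-[2+2] sequence (the ruthenium carbene loads at the C1 vinyl group, adds across the C10 methylene and releases ethene), the closest known reaction type being the metathesis of diallyl sulfides to 2,5-dihydrothiophenes with second-generation ruthenium catalysts. One bond closes two rings: the five-membered 2,5-dihydrothiophene (C10, C1, C2, S, C14) by a favourable five-ring closure of a 1,6-diene, and thereby, transannularly across the eleven-membered thiacycle, the ten-membered carbocycle C1–C10. No new stereocentre arises; the only stereochemical element, the C1=C10 geometry, is dictated by the small ring, in which C14 and C2 must be cis, so that C9 and C2 are trans and the olefin is trans within the ten-membered ring. The step needs site selectivity among four olefins and ring closure over oligomerisation: only the monosubstituted C1 vinyl and the 1,1-disubstituted C10 methylene are accessible, and the sulfur atom holds them in a 1,6 relationship, whereas the trisubstituted C4=C5 and the tetrasubstituted butenolide olefin should not engage. With the 2R configuration, sulfur occupies the site of the outward, olefin-eclipsing hydrogen on C2 of the crown conformer, so the bridge should add little strain to the trans,trans ring.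

Step 13
Reactants: 19 (2R,6R,8S)-13-acetoxy-2,14-epithio-8-(isobutyryloxy)germacra-1(10),4E,7(11)-trien-6,12-olide
Product: 20 (6R,8S)-13-acetoxy-8-(isobutyryloxy)germacra-1(10)E,4E,7(11)-trien-6,12-olide
Conditions: Raney Ni (W-2, deactivated in refluxing acetone), acetone–EtOH, 0 °C to rt
Reagents that add atoms: none
Why: reductive desulfurisation of the 2,5-dihydrothiophene cleaves both allylic C–S bonds with hydrogen delivery to C14 and C2, turning C14 into the methyl group and C2 into CH2 while the trisubstituted trans-olefin stays in place; deactivated nickel should spare the hindered olefins and the esters.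

Step 14
Reactants: 20 (6R,8S)-13-acetoxy-8-(isobutyryloxy)germacra-1(10)E,4E,7(11)-trien-6,12-olide
Product: 22 (1R,4R,5R,6S,8S,10R)-13-acetoxy-1,10:4,5-diepoxy-8-(isobutyryloxy)germacr-7(11)-en-6,12-olide, via monoepoxide 21 (not isolated)
Conditions: mCPBA (2.4 equiv), NaHCO3, CH2Cl2, 0 °C
Reagents that add atoms: meta-chloroperoxybenzoic acid, OOC(=O)c1cccc(Cl)c1
Why: Prilezhaev epoxidation, in which the crown conformer (C14 and C15 syn, H1 and H5 pointing into the ring) exposes only the outer face of each E-olefin, so peripheral attack should give the 1R,10R and 4R,5R trans-epoxides while the electron-poor tetrasubstituted butenolide olefin stays inert and the buffer prevents transannular cyclisation.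

Compound list
1 | (2R)-2-vinyloxirane | C=C[C@@H]1CO1 | starting material
2 | (3S)-hex-1-en-5-yn-3-ol | O[C@H](C=C)CC#C | intermediate
3 | [(1E,4S)-4-(dimethylalumanyloxy)-2-methylhexa-1,5-dien-1-yl]dimethylalumane (alkenylalane) | C[Al](C)O[C@H](C=C)C/C(C)=C/[Al](C)C | intermediate
4 | (3S,5E)-6-iodo-5-methylhexa-1,5-dien-3-ol | O[C@H](C=C)C/C(C)=C/I | intermediate
5 | S-[(3R,5E)-6-iodo-5-methylhexa-1,5-dien-3-yl] ethanethioate | CC(=O)S[C@@H](C=C)C/C(C)=C/I | intermediate
6 | 3-chloro-2-(chloromethyl)prop-1-ene | ClCC(=C)CCl | starting material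
7 | tributyl[2-(chloromethyl)prop-2-en-1-yl]stannane | ClCC(=C)C[Sn](CCCC)(CCCC)CCCC | intermediate
8 | furan-3,4-diyldimethanol | OCc1cocc1CO | starting material
9 | [4-(hydroxymethyl)furan-3-yl]methyl acetate | CC(=O)OCc1cocc1CO | intermediate
10 | (4-formylfuran-3-yl)methyl acetate | CC(=O)OCc1cocc1C=O | intermediate
11 | {4-[(1S)-3-(chloromethyl)-1-hydroxybut-3-en-1-yl]furan-3-yl}methyl acetate | CC(=O)OCc1cocc1[C@@H](O)CC(=C)CCl | intermediate
12 | (1S)-1-[4-(acetoxymethyl)furan-3-yl]-3-(chloromethyl)but-3-en-1-yl 2-methylpropanoate | CC(=O)OCc1cocc1[C@@H](OC(=O)C(C)C)CC(=C)CCl | intermediate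
13 | (1S)-1-[4-(acetoxymethyl)-2-hydroxy-5-oxo-2,5-dihydrofuran-3-yl]-3-(chloromethyl)but-3-en-1-yl 2-methylpropanoate (lactol, hemiacetal carbon C6 as epimer mixture) | CC(=O)OCC1=C([C@@H](OC(=O)C(C)C)CC(=C)CCl)C(O)OC1=O | intermediate
14 | (3R,5E)-6-iodo-5-methylhexa-1,5-diene-3-thiol | S[C@@H](C=C)C/C(C)=C/I | intermediate
15 | sulfide lactol: 13 with Cl replaced by the (3R,5E)-6-iodo-5-methylhexa-1,5-dien-3-ylsulfanyl group | CC(=O)OCC1=C([C@@H](OC(=O)C(C)C)CC(=C)CS[C@@H](C=C)C/C(C)=C/I)C(O)OC1=O | intermediate
16 | methyl (2Z,4S)-2-(acetoxymethyl)-3-formyl-6-({[(3R,5E)-6-iodo-5-methylhexa-1,5-dien-3-yl]sulfanyl}methyl)-4-(2-methylpropanoyloxy)hepta-2,6-dienoate | COC(=O)/C(COC(C)=O)=C(C=O)/[C@@H](OC(=O)C(C)C)CC(=C)CS[C@@H](C=C)C/C(C)=C/I | intermediate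
17 | hydroxy ester: eleven-membered thiacycle with free 6R carbinol and E methyl ester (C12) not yet lactonised | COC(=O)/C(COC(C)=O)=C1/[C@@H](OC(=O)C(C)C)CC(=C)CS[C@@H](C=C)C/C(C)=C/[C@H]1O | intermediate
18 | eleven-membered thiacycle C6–C5=C4(CH3)–C3H2–C2H(CH=CH2)–S–C14H2–C10(=CH2)–C9H2–C8H(OiBu)–C7, fused at C6/C7 to the 13-acetoxy butenolide; 2R,6R,8S,4E | CC(=O)OCC1=C2[C@@H](OC(=O)C(C)C)CC(=C)CS[C@@H](C=C)C/C(C)=C/[C@H]2OC1=O | intermediate
19 | (2R,6R,8S)-13-acetoxy-2,14-epithio-8-(isobutyryloxy)germacra-1(10),4E,7(11)-trien-6,12-olide | CC(=O)OCC1=C2[C@@H](OC(=O)C(C)C)CC3=C[C@@H](C/C(C)=C/[C@H]2OC1=O)SC3 | intermediate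
20 | (6R,8S)-13-acetoxy-8-(isobutyryloxy)germacra-1(10)E,4E,7(11)-trien-6,12-olide | CC(=O)OCC1=C2[C@@H](OC(=O)C(C)C)C/C(C)=C/CC/C(C)=C/[C@H]2OC1=O | intermediate
21 | (1R,6R,8S,10R)-13-acetoxy-1,10-epoxy-8-(isobutyryloxy)germacra-4E,7(11)-dien-6,12-olide | CC(=O)OCC1=C2[C@@H](OC(=O)C(C)C)C[C@@]3(C)O[C@@H]3CC/C(C)=C/[C@H]2OC1=O | intermediate
22 | (1R,4R,5R,6S,8S,10R)-13-acetoxy-1,10:4,5-diepoxy-8-(isobutyryloxy)germacr-7(11)-en-6,12-olide | CC(=O)OCC1=C2[C@@H](OC(=O)C(C)C)C[C@@]3(C)O[C@@H]3CC[C@@]3(C)O[C@@H]3[C@H]2OC1=O | target

Total step count: 14. Longest linear sequence: 10 steps (steps 5 to 14, from 8 to 22).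

Steps most likely to fail

Step 13. On the nickel surface, cleavage of the two allylic C–S bonds may be accompanied by double-bond migration or saturation, and by hydrogenolysis of allylic C–O bonds. The fallback is a homogeneous radical-chain desulfurisation that sets out from 19 and returns to the route at 20. With Bu3SnH and AIBN in benzene at 80 °C, stannyl radicals attack sulfur and each allylic C–S bond homolyses. The resulting allyl radicals should take hydrogen from the tin hydride at the less substituted terminus, first at C14 and then at C2, which keeps the trisubstituted trans-olefin. No further compound is formed on the way (F0).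

Step 11. The chromium-mediated closure of the eleven-membered ring may be overtaken by oligomerisation, and facial control at C6 may be insufficient. The fallback reverses the order of the two ring closures; it sets out from 16 and returns at 19. Metathesis of 16 under the conditions of step 12 is then an ordinary five-ring closure of an open-chain diallyl sulfide and should give the dihydrothiophene aldehyde ester F1, in which the olefin geometry is already locked. Nozaki–Hiyama–Kishi coupling of F1 under the conditions of step 11, using the ligand enantiomer that delivers 6R, then closes the ten-membered carbocycle through a different, more rigid transition state to the hydroxy ester F2, which lactonises to 19.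

Step 9. Proton abstraction from the furan endoperoxide may be unselective, which would lose the regiocontrol between C6 and C12. The fallback replaces the kinetic deprotonation by a reduction–oxidation sequence; it sets out from 12 and returns at 13. Photo-oxygenation of 12 without base at −78 °C gives the furan endoperoxide F3, which is reduced in the flask with Me2S to the Z-enedial F4, present as its cyclic bis-hemiacetal. TEMPO (cat.) with PhI(OAc)2 then oxidises one hemiacetal carbon to the lactone; the bulky oxoammonium salt should abstract hydride at the less hindered C12 and deliver 13.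

Further compounds
F0 | step 13 | none | none
F1 | step 11 | methyl (2Z,4S)-2-(acetoxymethyl)-3-formyl-5-{(5R)-5-[(2E)-3-iodo-2-methylprop-2-en-1-yl]-2,5-dihydrothiophen-3-yl}-4-(2-methylpropanoyloxy)pent-2-enoate | COC(=O)/C(COC(C)=O)=C(C=O)/[C@@H](OC(=O)C(C)C)CC1=C[C@@H](C/C(C)=C/I)SC1
F2 | step 11 | hydroxy ester of 19: 2,14-epithio ten-membered carbocycle with free 6R carbinol and E methyl ester (C12) not yet lactonised | COC(=O)/C(COC(C)=O)=C1/[C@@H](OC(=O)C(C)C)CC2=C[C@@H](C/C(C)=C/[C@H]1O)SC2
F3 | step 9 | furan endoperoxide of 12 (2,3,7-trioxabicyclo[2.2.1]hept-5-ene bearing the acetoxymethyl group and the C8 side chain of 12) | CC(=O)OCC1=C([C@@H](OC(=O)C(C)C)CC(=C)CCl)C2OOC1O2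
F4 | step 9 | (2Z)-2-(acetoxymethyl)-3-[(1S)-3-(chloromethyl)-1-(2-methylpropanoyloxy)but-3-en-1-yl]but-2-enedial | O=C/C(COC(C)=O)=C(\C=O)[C@@H](OC(=O)C(C)C)CC(=C)CCl
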